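**Plan**

Numbering (longipinane): C1 is the ring C=O, C2=C3(CH3), C4 and C11 are the bridgeheads, C5 and C10(CH3) the one-carbon bridges, C6 is C(CH3)2, then C7(OAng)–C8–C9(OAc). The retrosynthesis cuts the two esters, the C9–O bond (back to a C8=C9 enone), the C1 oxygen (back to the allylic CH2), one C6–CH3 bond, and then C8–C9 and C10–C11 together.
Enabling feature: the seven-membered ring C5–C6–C7–C8–C9–C10–C11 is a five-carbon unit C8–C7(O)–C6–C5–C11 plus a two-carbon unit C9–C10. With a C6–C11 bond in place of C10–C11, the five carbons are a 2-siloxyvinylcyclopropane fused to the cyclohexene ring (C1–C5, C11) and C9=C10 is an isopropenyl group on C4, so a rhodium-catalysed (5+2) cycloaddition closes the seven-membered ring and the cyclobutane (C4–C5–C11–C10) in one event. The siloxy group activates the cyclopropane, carries the C7 oxygen and later delivers the second C6 methyl.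
Forward order: Diels–Alder of a cyclopropene ester with a triene (six-membered ring and cyclopropane), methyl ketone and silyl enol ether, (5+2) (seven- and four-membered rings), C6 methylation, C1 oxidation, C8=C9 dehydrogenation, C9–OH by conjugate borylation, C7–OH/C9–OAc by Evans–Tishchenko reaction, angelate.
Stereochemistry: the endo Diels–Alder fixes C4/C5/C11 (relative; racemic). The (5+2) is stereospecific (retention at C11, suprafacial on the alkene) and sets C10. C9 is set by a CuCl/(R,S)-Josiphos catalyst, which also turns the two enantiomeric series into separable diastereomers and so fixes the absolute configuration. C7 follows from C9 by intramolecular hydride delivery.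

Key step: step 8

Remark: compounds 8–17 are racemic; each SMILES shows the enantiomer that leads to 23, and the material of the other series leaves the route in step 12 as a C9 diastereomer of 19, so at most half of 17 can be carried on.
Assumption: with (R,S)-Josiphos the Cu–Bpin species adds to the Re face of C9 of enone 17 (the face on the C11 side in the enantiomer that leads to 23); if the opposite sense is found, the (S,R) ligand is used.

**Route**

Step 1
Reactants: 1 ethyl diazoacetate; 2 acetylene
Product: 3 ethyl cycloprop-2-ene-1-carboxylate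
Conditions: Rh2(OAc)4 (0.5 mol %), CH2Cl2 saturated with 2, slow addition of 1, 0 °C to rt; product kept as a cold solution
Reagents that add atoms: none
Why: Rhodium-carbenoid [2+1] addition to the alkyne (cyclopropenation); the achiral cyclopropene is kept in solution because it dimerises by an ene reaction when neat.

Step 2
Reactants: 4 2-(triphenylphosphoranylidene)propanal; 5 methacrolein
Product: 6 (2E)-2,4-dimethylpenta-2,4-dienal
Conditions: toluene, 90 °C
Reagents that add atoms: none
Why: Wittig olefination with a carbonyl-stabilised ylide, which should give the (E)-enal (CHO trans to the isopropenyl group).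

Step 3
Reactants: 6 (2E)-2,4-dimethylpenta-2,4-dienal
Product: 7 (3E)-2,4-dimethylhexa-1,3,5-triene
Conditions: Ph3PCH3Br, KOtBu, Et2O, 0 °C to rt; product distilled into pentane
Reagents that add atoms: methyltriphenylphosphonium bromide, C[P+](c1ccccc1)(c1ccccc1)c1ccccc1.[Br-]
Why: Wittig methylenation of the aldehyde leaves the 3E geometry untouched, so the vinyl/C3=C4 diene can reach the s-cis form with the isopropenyl group outside.

Step 4
Reactants: 3 ethyl cycloprop-2-ene-1-carboxylate; 7 (3E)-2,4-dimethylhexa-1,3,5-triene
Product: 8 rac-ethyl 3-methyl-2-(prop-1-en-2-yl)bicyclo[4.1.0]hept-3-ene-7-carboxylate (2-isopropenyl cis to C7; ester exo)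
Conditions: CH2Cl2/pentane, BHT (cat.), 0 °C to rt
Reagents that add atoms: none
Why: Diels–Alder reaction of a strained cyclopropene in which the diene adds anti to the ester with C7–H endo, so the (E)-isopropenyl group should end cis to the cyclopropane and the ester exo (relative configuration of C4, C5, C11); the second diene unit carries a Z substituent and cannot react.

Step 5
Reactants: 8 rac-ethyl 3-methyl-2-(prop-1-en-2-yl)bicyclo[4.1.0]hept-3-ene-7-carboxylate
Product: 9 rac-ethyl 3,7-dimethyl-2-(prop-1-en-2-yl)bicyclo[4.1.0]hept-3-ene-7-carboxylate (7-methyl exo; ester endo)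
Conditions: LiN(iPr)2, THF, −78 °C; MeI, DMPU, −78 to −20 °C
Reagents that add atoms: iodomethane, CI
Why: Alkylation of the cyclopropanecarboxylate enolate from the open exo face should put CH3 exo and turn the ester endo, that is cis to the isopropenyl-bearing carbon as the (5+2) step needs.

Step 6
Reactants: 9 rac-ethyl 3,7-dimethyl-2-(prop-1-en-2-yl)bicyclo[4.1.0]hept-3-ene-7-carboxylate
Product: 11 rac-1-[3,7-dimethyl-2-(prop-1-en-2-yl)bicyclo[4.1.0]hept-3-en-7-yl]ethan-1-one (acetyl endo), via alpha-silyl ketone 10 (not isolated)
Conditions: Me3SiCH2Li (2.5 equiv), pentane/THF, 0 °C to rt; then MeOH, rt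
Reagents that add atoms: (trimethylsilyl)methyllithium, [Li]C[Si](C)(C)C
Why: Addition of the silylmethyllithium to the ester stops at the ketone level because the α-silyl ketone is deprotonated at once, and methanolysis then removes silicon to leave the methyl ketone.

Step 7
Reactants: 11 rac-1-[3,7-dimethyl-2-(prop-1-en-2-yl)bicyclo[4.1.0]hept-3-en-7-yl]ethan-1-one
Product: 12 rac-triethyl({1-[3,7-dimethyl-2-(prop-1-en-2-yl)bicyclo[4.1.0]hept-3-en-7-yl]ethenyl}oxy)silane
Conditions: LiN(iPr)2, THF, −78 °C; Et3SiCl, −78 to 0 °C
Reagents that add atoms: chlorotriethylsilane, CC[Si](Cl)(CC)CC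
Why: Kinetic enolisation of the methyl ketone (C6 is quaternary, so C8 is the only α-position) and O-silylation give the 2-siloxyvinylcyclopropane.

Step 8
Reactants: 12 rac-triethyl({1-[3,7-dimethyl-2-(prop-1-en-2-yl)bicyclo[4.1.0]hept-3-en-7-yl]ethenyl}oxy)silane
Product: 13 rac-7-(triethylsilyloxy)-13-norlongipina-2,6-diene (tricyclic silyl enol ether with C4/C5/C10/C11 as in 23)
Conditions: [Rh(CO)2Cl]2 (5 mol %), degassed toluene, 60–80 °C
Reagents that add atoms: none
Why: Proposed new method: monovalent rhodium adds oxidatively into the C6–C11 bond of the all-cis siloxyvinylcyclopropane to give a rhodacycle (η3-allyl over C6–C7–C8, σ-bond to C11), the isopropenyl group on C4 inserts at the allyl terminus through its CH2 carbon (C8–C9), and reductive elimination from the resulting five-membered rhodacycle (Rh, C10, C4, C5, C11) makes C10–C11; the closest known reaction type is the rhodium-catalysed intramolecular (5+2) cycloaddition of vinylcyclopropanes, siloxy-substituted ones included, with tethered alkenes, the new element being a one-atom tether from the cyclopropane so that a four-membered ring results. The seven-membered ring (C5–C6–C7–C8–C9–C10–C11) is closed as the (5+2) ring by allyl–alkene insertion and C–C reductive elimination, and the cyclobutane (C4–C5–C11–C10) is closed in that same reductive elimination across the existing C4–C5 link. C11 is set with retention (C10 takes the place of the departing C6 on the face cis to the C4 substituent, which the endo Diels–Alder adduct provides), C10 is set by suprafacial addition to the only alkene face that can reach both C8 and C11 (its CH3 ends syn to the C1–C3 bridge), and C4 and C5 are carried through unchanged. The step needs cleavage of C6–C11 rather than C6–C5, which is expected because only the C6–C11 rhodacycle lets the alkene chelate through C4, and it needs the C9-to-C8/C10-to-C11 sense of union rather than the reverse sense, which would give a less strained bicyclo[3.2.1] isomer; the short C4 link, which holds C10 beside Rh–C11 so that only the distal carbon C9 reaches the distal allyl carbon C8, is what should secure this. β-Hydride elimination from the tertiary alkylrhodium and the thermal homodienyl hydrogen shift of the cis-substituted cyclopropane are the competing processes, to be held back by working at or below 80 °C.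

Step 9
Reactants: 13 rac-7-(triethylsilyloxy)-13-norlongipina-2,6-diene
Product: 15 rac-longipin-2-en-7-one, via lithium enolate 14 (not isolated)
Conditions: MeLi, THF, 0 °C to rt; then MeI, DMPU, −78 to 0 °C
Reagents that add atoms: iodomethane, CI
Why: Methyllithium cleaves the silyl enol ether to the regiodefined tetrasubstituted lithium enolate, which is C-methylated at C6 to complete the gem-dimethyl group without creating a stereocentre.

Step 10
Reactants: 15 rac-longipin-2-en-7-one
Product: 16 rac-longipin-2-ene-1,7-dione
Conditions: Rh2(C6H10NO)4 (dirhodium tetracaprolactamate, 1 mol %), t-BuOOH (5 equiv), K2CO3, CH2Cl2, rt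
Reagents that add atoms: tert-butyl hydroperoxide, CC(C)(C)OO
Why: Catalytic allylic oxidation of the trisubstituted ring alkene at its only accessible allylic CH2 (C1), as in the α-pinene to verbenone oxidation; C4 is now a bridgehead and no longer competes.

Step 11
Reactants: 16 rac-longipin-2-ene-1,7-dione
Product: 17 rac-longipina-2,8-diene-1,7-dione
Conditions: 2-iodoxybenzoic acid (IBX, 2.5 equiv), DMSO/toluene, 70 °C
Reagents that add atoms: none
Why: IBX dehydrogenation of the saturated ketone; C6 is quaternary, so the new double bond can only form between C8 and C9.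

Step 12
Reactants: 17 rac-longipina-2,8-diene-1,7-dione
Product: 19 (4R,5S,9R,10R,11R)-9-hydroxylongipin-2-ene-1,7-dione (single enantiomer), via pinacol boronate 18 (not isolated)
Conditions: CuCl (5 mol %), NaOtBu (10 mol %), (R,S)-Josiphos (6 mol %), B2pin2, MeOH, THF, rt; then NaBO3·4H2O, THF/H2O, rt; chromatographic separation of 19 from the C9 diastereomer that arises from the other enantiomer of 17
Reagents that add atoms: bis(pinacolato)diboron, CC1(C)OB(OC1(C)C)B1OC(C)(C)C(C)(C)O1 (boron of 18); sodium perborate, [Na+].[Na+].O[B-]1(O)OO[B-](O)(O)OO1 (oxygen of 19)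
Why: Copper-catalysed enantioselective conjugate borylation followed by stereoretentive C–B oxidation; the two faces of C8=C9 differ only through the remote C1=O/C3–CH3 pair, so the catalyst should decide and add boron to the Re face of C9 in both enantiomers of 17, which turns one enantiomer into 19 and the other into a separable diastereomer with the mirror-image core, while the β,β-disubstituted C2=C3 enone should not react.

Step 13
Reactants: 19 (4R,5S,9R,10R,11R)-9-hydroxylongipin-2-ene-1,7-dione
Product: 20 (4R,5S,7R,9R,10R,11R)-9-acetoxy-7-hydroxylongipin-2-en-1-one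
Conditions: CH3CHO (6 equiv), SmI2 (0.3 equiv), THF, −10 °C
Reagents that add atoms: acetaldehyde, CC=O
Why: Evans–Tishchenko reaction: hydride is passed intramolecularly from the samarium-bound acetaldehyde adduct on O9 to the same face of C7, so the new C7–OH should be trans (1,3-anti) to the C9 acetate, which is installed in the same event.

Step 14
Reactants: 20 (4R,5S,7R,9R,10R,11R)-9-acetoxy-7-hydroxylongipin-2-en-1-one; 21 angelic acid
Product: 23 (4R,5S,7R,9R,10R,11R)-9-acetoxy-7-angeloyloxylongipin-2-en-1-one (target), via mixed anhydride 22 (not isolated)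
Conditions: 21, 2,4,6-Cl3C6H2COCl, Et3N, toluene, rt; then 20, 80 °C
Reagents that add atoms: none
Why: Yamaguchi esterification through the mixed anhydride of angelic acid, conditions under which the (Z)-2-methylbut-2-enoate should not isomerise to the tiglate.

**Compound list**

1 | ethyl diazoacetate | CCOC(=O)C=[N+]=[N-] | starting material
2 | acetylene | C#C | starting material
3 | ethyl cycloprop-2-ene-1-carboxylate | CCOC(=O)C1C=C1 | intermediate
4 | 2-(triphenylphosphoranylidene)propanal | CC(C=O)=P(c1ccccc1)(c1ccccc1)c1ccccc1 | starting material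
5 | methacrolein | CC(=C)C=O | starting material
6 | (2E)-2,4-dimethylpenta-2,4-dienal | O=C/C(C)=C/C(C)=C | intermediate
7 | (3E)-2,4-dimethylhexa-1,3,5-triene | C=C/C(C)=C/C(C)=C | intermediate
8 | rac-ethyl 3-methyl-2-(prop-1-en-2-yl)bicyclo[4.1.0]hept-3-ene-7-carboxylate (isopropenyl cis to C7, ester exo) | CCOC(=O)[C@H]1[C@@H]2CC=C(C)[C@H](C(C)=C)[C@@H]21 | intermediate
9 | rac-ethyl 3,7-dimethyl-2-(prop-1-en-2-yl)bicyclo[4.1.0]hept-3-ene-7-carboxylate (7-methyl exo, ester endo) | CCOC(=O)[C@]1(C)[C@@H]2CC=C(C)[C@H](C(C)=C)[C@@H]21 | intermediate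
10 | rac-1-[3,7-dimethyl-2-(prop-1-en-2-yl)bicyclo[4.1.0]hept-3-en-7-yl]-2-(trimethylsilyl)ethan-1-one | C[Si](C)(C)CC(=O)[C@]1(C)[C@@H]2CC=C(C)[C@H](C(C)=C)[C@@H]21 | intermediate
11 | rac-1-[3,7-dimethyl-2-(prop-1-en-2-yl)bicyclo[4.1.0]hept-3-en-7-yl]ethan-1-one (acetyl endo) | CC(=O)[C@]1(C)[C@@H]2CC=C(C)[C@H](C(C)=C)[C@@H]21 | intermediate
12 | rac-triethyl({1-[3,7-dimethyl-2-(prop-1-en-2-yl)bicyclo[4.1.0]hept-3-en-7-yl]ethenyl}oxy)silane | C=C(O[Si](CC)(CC)CC)[C@]1(C)[C@@H]2CC=C(C)[C@H](C(C)=C)[C@@H]21 | intermediate
13 | rac-7-(triethylsilyloxy)-13-norlongipina-2,6-diene | CC[Si](CC)(CC)OC=1CC[C@@]2(C)[C@@H]3CC=C(C)[C@H]2[C@@H]3C=1C | intermediate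
14 | lithium enolate of rac-13-norlongipin-2-en-7-one (C6=C7) | [Li+].[O-]C=1CC[C@@]2(C)[C@@H]3CC=C(C)[C@H]2[C@@H]3C=1C | intermediate
15 | rac-longipin-2-en-7-one | O=C1CC[C@@]2(C)[C@@H]3CC=C(C)[C@H]2[C@@H]3C1(C)C | intermediate
16 | rac-longipin-2-ene-1,7-dione | O=C1CC[C@@]2(C)[C@@H]3C(=O)C=C(C)[C@H]2[C@@H]3C1(C)C | intermediate
17 | rac-longipina-2,8-diene-1,7-dione | O=C1C=C[C@@]2(C)[C@@H]3C(=O)C=C(C)[C@H]2[C@@H]3C1(C)C | intermediate
18 | 9-(4,4,5,5-tetramethyl-1,3,2-dioxaborolan-2-yl)longipin-2-ene-1,7-dione (boron on the C11 face) | O=C1C[C@@H](B4OC(C)(C)C(C)(C)O4)[C@@]2(C)[C@@H]3C(=O)C=C(C)[C@H]2[C@@H]3C1(C)C | intermediate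
19 | (4R,5S,9R,10R,11R)-9-hydroxylongipin-2-ene-1,7-dione | O=C1C[C@@H](O)[C@@]2(C)[C@@H]3C(=O)C=C(C)[C@H]2[C@@H]3C1(C)C | intermediate
20 | (4R,5S,7R,9R,10R,11R)-9-acetoxy-7-hydroxylongipin-2-en-1-one | O[C@@H]1C[C@@H](OC(C)=O)[C@@]2(C)[C@@H]3C(=O)C=C(C)[C@H]2[C@@H]3C1(C)C | intermediate
21 | angelic acid, (Z)-2-methylbut-2-enoic acid | C/C=C(/C)C(=O)O | starting material
22 | (Z)-2-methylbut-2-enoic 2,4,6-trichlorobenzoic anhydride | C/C=C(/C)C(=O)OC(=O)c1c(Cl)cc(Cl)cc1Cl | intermediate
23 | (4R,5S,7R,9R,10R,11R)-9-acetoxy-7-angeloyloxylongipin-2-en-1-one | C/C=C(/C)C(=O)O[C@@H]1C[C@@H](OC(C)=O)[C@@]2(C)[C@@H]3C(=O)C=C(C)[C@H]2[C@@H]3C1(C)C | target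

**Count and risks**

Total steps: 14. Longest linear sequence: 13 steps (steps 2–14, from methacrolein 5).

Steps most likely to fail:

Step 8. The rhodacycle may undergo β-hydride elimination instead of the cyclobutane-forming reductive elimination, the alkene may be taken up in the reverse sense, or the vinylcyclopropane may isomerise to a cyclopentene. The fallback makes the two bonds one after the other with established reactions, setting out from ketone 11 and coming back at dienedione 17. Hydroboration of the isopropenyl group of 11 (9-borabicyclo[3.3.1]nonane, then NaBO3) gives the primary alcohol F1, which is converted in one flask (TEMPO, PhI(OAc)2, NH4OAc) into the nitrile F2. Me3SiI opens the acetyl-activated cyclopropane by homoconjugate addition of iodide at C11 with inversion to give the iodo silyl enol ether F3. KN(SiMe3)2 then closes the cyclobutane by intramolecular alkylation of the tertiary nitrile anion (4-exo-tet, second inversion at C11, hence overall retention) to give the bicyclo[3.1.1]heptene nitrile F4; only the C10 epimer with the nitrile on the C5 side can go on. Fluoride-mediated methylation of the silyl enol ether (BnMe3NF, MeI) gives the gem-dimethyl keto nitrile F5. After protection of the ketone in the flask as its lithium enolate (LiN(iPr)2), i-Bu2AlH reduces the nitrile to the keto aldehyde F6. Intramolecular aldol condensation (KOH, MeOH) closes the seven-membered ring as the enone F7, and the allylic oxidation of step 10 converts F7 into 17.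

Step 12. Facial discrimination at C9 may be poor, or the two diastereomeric series may not separate. The fallback sets out from 17 and comes back at 19. Catalytic asymmetric nucleophilic epoxidation of the C8=C9 enone (t-BuOOH, La(OiPr)3/(R)-BINOL/Ph3As=O) gives the epoxy ketone F8 from the enantiomer of 17 that leads to 23. The other enantiomer gives a diastereomeric epoxide with the mirror-image core, and this pair should be easier to separate than the hydroxy ketones. SmI2 (THF/MeOH, −90 °C) then cleaves the α-C–O bond of F8 reductively and leaves the C9 hydroxyl of 19.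

Step 4. The cyclopropene ester may be lost by ene oligomerisation before it adds, or the endo/anti selectivity may be low. The fallback sets out from 3 and comes back at 8. Saponification (KOH, MeOH) gives cycloprop-2-ene-1-carboxylic acid F9, which is converted through its pivalic mixed anhydride and lithiated oxazolidin-2-one into the crystalline, storable acyl oxazolidinone F10, a dienophile of established endo/anti selectivity. Cycloaddition with 7 gives the imide F11, and ethanolysis (Ti(OEt)4, EtOH) returns ester 8.

Further compounds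
F1 | step 8 | rac-2-[7-acetyl-3,7-dimethylbicyclo[4.1.0]hept-3-en-2-yl]propan-1-ol (mixture at the new CH) | CC(=O)[C@]1(C)[C@@H]2CC=C(C)[C@H](C(C)CO)[C@@H]21
F2 | step 8 | rac-2-[7-acetyl-3,7-dimethylbicyclo[4.1.0]hept-3-en-2-yl]propanenitrile | CC(=O)[C@]1(C)[C@@H]2CC=C(C)[C@H](C(C)C#N)[C@@H]21
F3 | step 8 | rac-2-{5-iodo-2-methyl-6-[3-(trimethylsilyloxy)but-2-en-2-yl]cyclohex-2-en-1-yl}propanenitrile (iodine trans to the C6 side chain) | CC(O[Si](C)(C)C)=C(C)[C@@H]1[C@@H](I)CC=C(C)[C@@H]1C(C)C#N
F4 | step 8 | rac-2,6-dimethyl-7-[3-(trimethylsilyloxy)but-2-en-2-yl]bicyclo[3.1.1]hept-2-ene-6-carbonitrile | N#C[C@@]1(C)[C@@H]2CC=C(C)[C@H]1[C@@H]2C(C)=C(C)O[Si](C)(C)C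
F5 | step 8 | rac-2,6-dimethyl-7-(2-methyl-3-oxobutan-2-yl)bicyclo[3.1.1]hept-2-ene-6-carbonitrile | N#C[C@@]1(C)[C@@H]2CC=C(C)[C@H]1[C@@H]2C(C)(C)C(C)=O
F6 | step 8 | rac-2,6-dimethyl-7-(2-methyl-3-oxobutan-2-yl)bicyclo[3.1.1]hept-2-ene-6-carbaldehyde | O=C[C@@]1(C)[C@@H]2CC=C(C)[C@H]1[C@@H]2C(C)(C)C(C)=O
F7 | step 8 | rac-longipina-2,8-dien-7-one | O=C1C=C[C@@]2(C)[C@@H]3CC=C(C)[C@H]2[C@@H]3C1(C)C
F8 | step 12 | 8,9-epoxylongipin-2-ene-1,7-dione (epoxide on the C11 face) | O=C1[C@H]4O[C@H]4[C@@]2(C)[C@@H]3C(=O)C=C(C)[C@H]2[C@@H]3C1(C)C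
F9 | step 4 | cycloprop-2-ene-1-carboxylic acid | OC(=O)C1C=C1
F10 | step 4 | 3-(cycloprop-2-ene-1-carbonyl)-1,3-oxazolidin-2-one | O=C(C1C=C1)N1CCOC1=O
F11 | step 4 | rac-3-{[3-methyl-2-(prop-1-en-2-yl)bicyclo[4.1.0]hept-3-en-7-yl]carbonyl}-1,3-oxazolidin-2-one (isopropenyl cis to C7, acyl exo) | O=C([C@H]1[C@@H]2CC=C(C)[C@H](C(C)=C)[C@@H]21)N1CCOC1=O
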